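# Total synthesis proposal for CNP0361406.8: both halves from the two antipodes of one furan–maleate cycloadduct

## Analysis of the target

1. CNP0361406.8 is an ester of two seco-cadinane units joined through the primary oxygen O14. One unit is a trans-fused cyclohexane/oxepinone (ε-lactone) with a free carboxylic acid. The other is a (2E)-2-(hydroxymethyl)acrylic acid carrying a 3-(hydroxymethyl)-6-isopropylcyclohex-2-enyl group.
2. Atom labels: in the lactone half the cyclohexane is C1, C6, C7, C8, C9, C10. C7 bears the isopropyl group, C10 the tertiary hydroxyl and C14H2O, C1 the lactone carbonyl C2, and C6 the alkene carbon C5. The seven-membered ring is C1–C2(=O)–O–C15H2–C4(C3O2H)=C5–C6. The cyclohexene half uses the same labels with primes: C6′ bears the acrylate C5′=C4′(C15′H2OH)–C3′, C7′ the isopropyl group, C1′=C10′ is the ring alkene and C10′ bears C14′H2OH.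
3. The lactone half has four contiguous stereocenters, C7 (R), C6 (S), C1 (S) and C10 (S). Isopropyl, C5 and C2 alternate up/down and are all equatorial; the C10 hydroxyl is equatorial and trans to C2, and C14 is axial and cis to C2.
4. The cyclohexene half has C6′ (S) and C7′ (S), again trans. When the two rings are laid over each other atom for atom, both centers have the opposite absolute sense to C6 and C7.
5. Sensitive features are:
   - the ε-lactone, which a free C14 hydroxyl three atoms from C2 would contract to the cis-fused γ-lactone;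
   - its allylic C15–O bond on an acrylate, open to SN2′ attack;
   - the tertiary β-hydroxy lactone;
   - the doubly allylic C6′–H, γ to an ester carbonyl, which lets the ring alkene drift into conjugation under base.
6. The difficulty lies less in the skeleton than in telling apart the two carboxyl-level carbons C2 and C5, in deciding which oxygen (O14 or O15) holds C2 at each stage, and in supplying two halves of opposite handedness.
7. The strategy rests on the cyclohexane of the lactone half. A tertiary carbinol C10 (with C14H2O) para to the isopropyl carbon C7, with carboxyl-derived carbons on the adjacent C1 and C6, is the imprint of a 2,5-disubstituted furan whose oxygen bridged C10 and C7 after a [4+2] cycloaddition with a maleate. The cyclohexene half is the same imprint after loss of C2 and the C10′ oxygen, so the mirror-image cycloadduct can serve it.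

## Retrosynthetic reasoning

**Ester link.** The last operation unmasks the tert-butyl ester and the two silyl ethers of 37 to give 39. Compound 37 is cut at the C14–O acyl bond, the only acyclic link between the halves, into hydroxy lactone 36 and acid 35. This makes the route convergent and leaves one esterification of a primary alcohol beside a tertiary one. The forward step must be fast and non-basic enough that O14 is acylated before it can attack C2.

**ε-Lactone.** Compound 36 comes from its silyl ether 25, which is cut at the C2–O15 ester bond to seco acid 24 (from 23 by removal of one silyl group). Closing the seven-membered ring by acyl activation, not by alkylation at C15, avoids a competing SN2′ closure at C5. O14 stays silylated so that C2 cannot fall back to the γ-lactone. Compound 23 arises from γ-lactone 20 by saponification and silylation of O14 in one flask.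

**C4=C5.** Compound 20 is cut at the C4=C5 double bond into aldehyde 19 and phosphonate 16, which brings C3, C4 and C15 at their final oxidation levels. Aldehyde 19 comes from alcohol 18 and this from acid 17. The free carboxyl on C6 can be reduced beside the lactone on C1, so the two carboxyl-level carbons delivered by the cycloaddition are distinguished without protecting groups. Phosphonate 16 is made from 13 through 14 by carboxylation with 15.

**Cyclohexene half.** Acid 35 is obtained from its tert-butyl ester 33. In 33 the ring alkene C1′=C10′ is disconnected by adding back a carboxyl on C1′ and a hydroxyl on C10′, that is, a decarboxylative dehydration of β-hydroxy acid 32. Compound 32 is the mirror image of 23, so it needs no route of its own: it follows from 26 through 27, 28 and 29 by the reactions that lead from 17 to 23. Forming the ring alkene after the olefination also avoids a β,γ-unsaturated aldehyde.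

**Resolution.** Acids 17 and 26 are the two enantiomers of racemic acid 10 and are separated as the mirror-image salts 11 and 12. Both antipodes are consumed, so nothing is discarded or recycled. The resolution is placed at 10, the last intermediate common to both halves that is a compact, polar acid.

**From 10 back to the cycloadduct.** Compound 10 is the C1 epimer of 9; the change from trans- to cis-fused γ-lactone is thermodynamically downhill. Compound 9 comes from 8 by hydrogenation of C7=C8 directed by the C10 hydroxyl, which sets C7. Compound 8 comes from 7 by reductive cleavage of the C7–O bond of the oxygen bridge. Cleavage must occur at the isopropyl bridgehead, which an ionisation mechanism favours; a hydrometalation would follow sterics to the other bridgehead and would not spare the lactone.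

**Key disconnection.** Compound 7 is cut at C10–C1 and C7–C6 to furfuryl half-ester 6. The intramolecular Diels–Alder reaction builds the carbocycle, the γ-lactone and the relative configuration of four stereocenters in one step. Half-ester 6 is the acylation product of alcohol 4 with anhydride 5. Because 6 is achiral, 7 is necessarily racemic.

**Furan.** Alcohol 4 comes from ester 3 by reduction, and 3 from bromofuran 1 and organozinc 2 by cross-coupling, which places the isopropyl group at the furan α-position without ambiguity.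

## Alternatives that were turned down

**Alternative 1:** organocatalytic assembly of the cyclohexene half.
- Disconnection: the cyclohexene ring is cut at C6′–C7′, C8′–C9′ and C1′=C10′ into 3-[(4-methoxybenzyl)oxy]propanal A1, (E)-3-methyl-1-nitrobut-1-ene A2 and ethyl 2-(diethoxyphosphoryl)acrylate A3.
- Forward key step: a secondary-amine-catalysed Michael addition of A1 to A2, then base-promoted addition of the nitronate to A3 and intramolecular Horner–Wadsworth–Emmons closure, give nitrocyclohexene ester A4 in one pot.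
- For: three bonds and the ring in one operation, with catalytic enantiocontrol at C6′/C7′. On this point it is stronger than the chosen route, which needs a resolution.
- Against:
  - A4 carries a nitro group on C8′ that the target lacks, and reductive removal of a secondary nitro group is unreliable.
  - The ester must be reduced to C14′.
  - The C5′ oxygen must be unveiled and oxidised to a β,γ-unsaturated, epimerisable aldehyde before the acrylate can be built.
  - Only the simpler half is addressed; the lactone half with its tertiary carbinol still needs a separate route.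
- Comparison: the chosen strategy offers, in place of asymmetric catalysis, one cycloadduct whose two enantiomers supply both halves, and it installs the acrylate before the ring alkene exists.

**Alternative 2:** biomimetic Baeyer–Villiger ring expansion.
- Disconnection: the O–C15 bond is removed, so that the ε-lactone A6 derives from the trans-fused β,γ-unsaturated decalone A5.
- Forward key step: a peracid or a Baeyer–Villiger monooxygenase inserts oxygen between C2 and C15.
- For: the lactone appears directly at the right oxidation level, and A6 already has O14 protected, which is equivalent to intermediate 25 here. On that point the two routes are equally strong.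
- Against:
  - The required migration of a primary allylic CH2 attached to an electron-poor alkene competes with migration of the secondary ring carbon C1, which normally wins, so the regioisomeric lactone is expected chemically.
  - C15 of A5 lies between a ketone and a vinylogous ester and invites conjugation of the alkene.
  - A5, with four stereocenters, needs a long synthesis of its own.
- Comparison: the chosen route forms the C2–O15 bond by acylation, whose regiochemistry is not in question, and obtains the ring carbons and the tertiary carbinol in one cycloaddition.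

**Alternative 3:** vinylcyclopropane retro-Claisen rearrangement.
- Disconnection: the O–C15 bond and the C4=C5 alkene are traced back to the cyclopropane-fused keto aldehyde A7.
- Forward key step: on warming, A7 undergoes a [3,3] shift to the 2,5-dihydrooxepine A8.
- For: a strain-driven, stereospecific pericyclic step that makes the oxacycle and the ring alkene together. As a ring-forming event it is more elegant than a lactonisation.
- Against:
  - A8 is an enol ether at C2, not a lactone.
  - C1 is sp2 and C10 is a ketone, so an oxidation at C2, a stereoselective reduction at C1 and a facially selective one-carbon addition at C10 are still needed on an acid-sensitive vinylogous ester.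
  - Enantioselective access to the cis-disposed cyclopropane A7 is long.
- Comparison: in the chosen route the C10 carbinol, its CH2O arm and the carboxyl level of C2 come directly from the furan and the maleate.

Key step: step 3

Assumption: one 1-phenylethylammonium salt of the (3aS,6R,7R,7aS) acid is taken to be less soluble than its diastereomer; the amine enantiomer that delivers it is fixed in a first screen and used in step 7, and the other serves in step 8.

## Route

Step 1
Reactants: 1 methyl 5-bromofuran-2-carboxylate; 2 isopropylzinc bromide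
Product: 3 methyl 5-(propan-2-yl)furan-2-carboxylate
Conditions: Pd(OAc)2 (1 mol %), CPhos (2 mol %), THF/toluene, 23 °C
Reagents that add atoms: none
Why: Negishi coupling; the electron-poor bromofuran adds to zerovalent palladium, and the bulky biarylphosphine makes reductive elimination faster than β-hydride elimination, so the secondary alkyl group is transferred without isomerisation to n-propyl.

Step 2
Reactants: 3 methyl 5-(propan-2-yl)furan-2-carboxylate
Product: 4 [5-(propan-2-yl)furan-2-yl]methanol
Conditions: LiAlH4, Et2O, 0 °C; H2O, aq. NaOH work-up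
Reagents that add atoms: none
Why: Hydride reduction of the ester to the primary alcohol; the furan is untouched and the basic work-up avoids acid, to which the electron-rich furfuryl alcohol is labile.

Step 3
Reactants: 4 [5-(propan-2-yl)furan-2-yl]methanol; 5 maleic anhydride
Product: 7 rac-exo-4-oxo-7-(propan-2-yl)-3,10-dioxatricyclo[5.2.1.0^1,5]dec-8-ene-6-carboxylic acid, via 5-isopropylfurfuryl hydrogen maleate 6 (not isolated)
Conditions: toluene, 23 °C (to 40 °C if acylation is slow), 3–5 d; adduct collected by crystallisation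
Reagents that add atoms: none
Why: The anhydride first acylates the furfuryl alcohol to half-ester 6; its furan then acts as diene and the tethered (Z)-enoate as dienophile in a concerted, suprafacial thermal [4+2] cycloaddition that forms C10–C1 and C7–C6. The closest known reaction type is the tandem acylation/intramolecular Diels–Alder reaction of furfuryl alcohols with maleic anhydride. The carbocycle is closed as a 7-oxanorbornene by the two new σ-bonds, and the γ-lactone is closed in the fused mode by the C10–C1 bond, because the three-atom O14–C2 tether lets only C1, not C6, reach C10. C10 and C7 are fixed by addition across one face of the furan, whose oxygen remains as the bridge; C1 and C6 are cis because the dienophile is (Z), and exo (on the face of the oxygen bridge) because the short tether cannot span the endo face. The step needs regio- and exo-selectivity, both secured by the tether, and a favourable equilibrium, which the alkyl-rich furan and crystallisation of the adduct should provide. The precursor is achiral, so 7 is formed as the racemate; the single antipodes are taken out in steps 7 and 8 and both are used.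

Step 4
Reactants: 7 rac-exo-4-oxo-7-(propan-2-yl)-3,10-dioxatricyclo[5.2.1.0^1,5]dec-8-ene-6-carboxylic acid
Product: 8 rac-(3aS,7S,7aR)-3a-hydroxy-1-oxo-6-(propan-2-yl)-1,3,3a,4,7,7a-hexahydro-2-benzofuran-7-carboxylic acid
Conditions: Et3SiH (5 equiv), BF3·OEt2 (3 equiv), CH2Cl2, −78 → −20 °C; aq. NaHCO3, then pH 3
Reagents that add atoms: none
Why: Proposed new method: BF3 on the bridge oxygen should ionise only the C7–O bond, which gives a tertiary allyl cation (C7–C8–C9), whereas cleavage at C10 would place the charge beside the acyloxymethyl carbon and the lactone; Et3SiH then delivers hydride to the less hindered terminus C9 (SN1′ sense), leaving C7=C8 and the C10 alkoxide; the closest known reaction types are the ionic hydrogenation of tertiary allylic ethers and the acid-mediated opening of furan Diels–Alder adducts and of 1,4-cineole; C10, C1 and C6 are not touched.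

Step 5
Reactants: 8 rac-(3aS,7S,7aR)-3a-hydroxy-1-oxo-6-(propan-2-yl)-1,3,3a,4,7,7a-hexahydro-2-benzofuran-7-carboxylic acid
Product: 9 rac-(3aS,6R,7R,7aR)-3a-hydroxy-1-oxo-6-(propan-2-yl)octahydro-2-benzofuran-7-carboxylic acid
Conditions: [Ir(cod)(PCy3)(py)]PF6 (5 mol %), H2 (1 atm), CH2Cl2, 23 °C
Reagents that add atoms: none
Why: Hydroxyl-directed homogeneous hydrogenation; the cationic iridium centre binds the homoallylic C10–OH (and the C6 carboxyl on the same face) and adds H2 to C7=C8 from that face, so H7 ends cis to the hydroxyl and the isopropyl group trans to both C10–OH and the C6 carboxyl, as in the target.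

Step 6
Reactants: 9 rac-(3aS,6R,7R,7aR)-3a-hydroxy-1-oxo-6-(propan-2-yl)octahydro-2-benzofuran-7-carboxylic acid
Product: 10 rac-(3aS,6R,7R,7aS)-3a-hydroxy-1-oxo-6-(propan-2-yl)octahydro-2-benzofuran-7-carboxylic acid
Conditions: DBU (4 equiv), toluene, 80 °C; then 1 M HCl
Reagents that add atoms: none
Why: Thermodynamic epimerisation α to the lactone carbonyl through the enolate; the trans-fused γ-lactone of 9 forces isopropyl and carboxyl axial, whereas inversion at C1 gives the cis-fused lactone with C2, the C6 carboxyl and isopropyl all equatorial, and C6 (α to a carboxylate) does not enolise under these conditions.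

Step 7
Reactants: 10 rac-(3aS,6R,7R,7aS)-3a-hydroxy-1-oxo-6-(propan-2-yl)octahydro-2-benzofuran-7-carboxylic acid
Product: 11 1-phenylethylammonium (3aS,6R,7R,7aS)-3a-hydroxy-1-oxo-6-(propan-2-yl)octahydro-2-benzofuran-7-carboxylate
Conditions: the appropriate enantiomer of 1-phenylethylamine (0.5 equiv), EtOH/EtOAc, 60 → 5 °C; one recrystallisation; mother liquor kept for step 8
Reagents that add atoms: 1-phenylethylamine, CC(N)c1ccccc1
Why: Classical resolution by fractional crystallisation of diastereomeric ammonium carboxylates; half an equivalent of amine should take out one enantiomer of the acid as the less soluble salt.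

Step 8
Reactants: 10 acid recovered from the mother liquor of step 7, enriched in the (3aR,6S,7S,7aR) enantiomer
Product: 12 1-phenylethylammonium (3aR,6S,7S,7aR)-3a-hydroxy-1-oxo-6-(propan-2-yl)octahydro-2-benzofuran-7-carboxylate
Conditions: 1-phenylethylamine (1 equiv on the enriched enantiomer) of the handedness required for 12, EtOH/EtOAc, 60 → 5 °C; one recrystallisation
Reagents that add atoms: 1-phenylethylamine, CC(N)c1ccccc1
Why: Salt 12 is the mirror image of 11 and therefore has the same low solubility, so crystallising the enriched acid with the antipodal amine should deliver the second enantiomer in the same way.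

Step 9
Reactants: 13 diethyl (2-hydroxyethyl)phosphonate
Product: 14 diethyl {2-[(tert-butyldimethylsilyl)oxy]ethyl}phosphonate
Conditions: TBSCl, imidazole, CH2Cl2, 23 °C
Reagents that add atoms: tert-butyl(chloro)dimethylsilane, CC(C)(C)[Si](C)(C)Cl
Why: Standard silylation of a primary alcohol.

Step 10
Reactants: 14 diethyl {2-[(tert-butyldimethylsilyl)oxy]ethyl}phosphonate; 15 di-tert-butyl dicarbonate
Product: 16 tert-butyl 3-[(tert-butyldimethylsilyl)oxy]-2-(diethoxyphosphoryl)propanoate
Conditions: LiN(iPr)2 (2.2 equiv), THF, −78 °C; then 15, −78 → −20 °C; aq. NH4Cl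
Reagents that add atoms: none
Why: α-Lithiation of the alkylphosphonate and C-acylation with the dicarbonate (a Claisen-type carboxylation) give the phosphonoacetate; the second equivalent of base is consumed by the more acidic product, and the low temperature suppresses β-elimination of silanolate.

Step 11
Reactants: 11 1-phenylethylammonium (3aS,6R,7R,7aS)-3a-hydroxy-1-oxo-6-(propan-2-yl)octahydro-2-benzofuran-7-carboxylate
Product: 18 (3aS,6R,7R,7aS)-3a-hydroxy-7-(hydroxymethyl)-6-(propan-2-yl)hexahydro-2-benzofuran-1(3H)-one, via free acid 17 (not isolated)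
Conditions: 1 M HCl/EtOAc, extract dried and concentrated; BH3·SMe2 (3 equiv), THF, 0 → 23 °C; MeOH quench
Reagents that add atoms: none
Why: After the salt is broken, borane reduces the free carboxylic acid through an acyloxyborane far faster than it attacks the lactone, so only C5 is taken to the alcohol and no stereocenter is touched.

Step 12
Reactants: 18 (3aS,6R,7R,7aS)-3a-hydroxy-7-(hydroxymethyl)-6-(propan-2-yl)hexahydro-2-benzofuran-1(3H)-one; 16 tert-butyl 3-[(tert-butyldimethylsilyl)oxy]-2-(diethoxyphosphoryl)propanoate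
Product: 20 tert-butyl (2E)-2-{[(tert-butyldimethylsilyl)oxy]methyl}-3-[(3aS,6R,7S,7aS)-3a-hydroxy-1-oxo-6-(propan-2-yl)octahydro-2-benzofuran-7-yl]prop-2-enoate, via aldehyde 19 (not isolated)
Conditions: Dess–Martin periodinane, CH2Cl2, 0 → 23 °C, filtered; then 16 (1.5 equiv), NaH (1.4 equiv), THF, 0 → 23 °C
Reagents that add atoms: none
Why: Dess–Martin oxidation followed by Horner–Wadsworth–Emmons olefination; the α-branched aldehyde and the α-substituted phosphonoacetate should favour the (E)-enoate (C6 trans to the ester, cis to C15), and C6, α to the aldehyde, already holds the more stable equatorial configuration, so transient enolisation cannot erode it.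

Step 13
Reactants: 20 tert-butyl (2E)-2-{[(tert-butyldimethylsilyl)oxy]methyl}-3-[(3aS,6R,7S,7aS)-3a-hydroxy-1-oxo-6-(propan-2-yl)octahydro-2-benzofuran-7-yl]prop-2-enoate
Product: 23 (1S,2S,5R,6S)-6-[(1E)-3-tert-butoxy-2-{[(tert-butyldimethylsilyl)oxy]methyl}-3-oxoprop-1-en-1-yl]-2-{[(tert-butyldiphenylsilyl)oxy]methyl}-2-hydroxy-5-(propan-2-yl)cyclohexane-1-carboxylic acid, via lithium carboxylate 21 (not isolated), via bis-silylated ester 22 (not isolated)
Conditions: LiOH·H2O (2 equiv), THF/H2O, 0 °C; evaporate, toluene azeotrope; TBDPSCl (2.5 equiv), imidazole (5 equiv), DMF, 23 °C; K2CO3 (cat.), MeOH/H2O, 0 °C; pH 5 buffer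
Reagents that add atoms: lithium hydroxide, [Li+].[OH-]; tert-butyl(chloro)diphenylsilane, CC(C)(C)[Si](Cl)(c1ccccc1)c1ccccc1
Why: Saponification opens the γ-lactone while the tert-butyl enoate and the silyl ether resist cold hydroxide; silylating the lithium salt caps the primary O14 before any acid is present, so the γ-lactone cannot re-form, the tertiary C10–OH is too hindered to react, and the silyl ester is cleaved by mild methanolysis.

Step 14
Reactants: 23 (1S,2S,5R,6S)-6-[(1E)-3-tert-butoxy-2-{[(tert-butyldimethylsilyl)oxy]methyl}-3-oxoprop-1-en-1-yl]-2-{[(tert-butyldiphenylsilyl)oxy]methyl}-2-hydroxy-5-(propan-2-yl)cyclohexane-1-carboxylic acid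
Product: 24 (1S,2S,5R,6S)-6-[(1E)-3-tert-butoxy-2-(hydroxymethyl)-3-oxoprop-1-en-1-yl]-2-{[(tert-butyldiphenylsilyl)oxy]methyl}-2-hydroxy-5-(propan-2-yl)cyclohexane-1-carboxylic acid
Conditions: HF·pyridine, pyridine, THF, 0 °C
Reagents that add atoms: none
Why: Buffered fluoride desilylation removes the unhindered allylic primary TBS ether much faster than the neopentyl-type TBDPS ether; the tert-butyl ester is inert.

Step 15
Reactants: 24 (1S,2S,5R,6S)-6-[(1E)-3-tert-butoxy-2-(hydroxymethyl)-3-oxoprop-1-en-1-yl]-2-{[(tert-butyldiphenylsilyl)oxy]methyl}-2-hydroxy-5-(propan-2-yl)cyclohexane-1-carboxylic acid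
Product: 25 tert-butyl (5aS,6R,9S,9aS)-9-{[(tert-butyldiphenylsilyl)oxy]methyl}-9-hydroxy-1-oxo-6-(propan-2-yl)-1,3,5a,6,7,8,9,9a-octahydro-2-benzoxepine-4-carboxylate
Conditions: 2-methyl-6-nitrobenzoic anhydride (MNBA, 1.3 equiv), DMAP (3 equiv), CH2Cl2 (2 mM), 23 °C, slow addition
Reagents that add atoms: none
Why: Shiina macrolactonisation under high dilution; the (E)-alkene holds C15–OH beside the equatorial C2 carboxyl, so the seven-membered ring should close readily, while the tertiary C10–OH, trans to C2, can neither be acylated nor form a β-lactone.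

Step 16
Reactants: 12 1-phenylethylammonium (3aR,6S,7S,7aR)-3a-hydroxy-1-oxo-6-(propan-2-yl)octahydro-2-benzofuran-7-carboxylate
Product: 27 (3aR,6S,7S,7aR)-3a-hydroxy-7-(hydroxymethyl)-6-(propan-2-yl)hexahydro-2-benzofuran-1(3H)-one, via free acid 26 (not isolated)
Conditions: 1 M HCl/EtOAc, extract dried and concentrated; BH3·SMe2 (3 equiv), THF, 0 → 23 °C; MeOH quench
Reagents that add atoms: none
Why: The same chemoselective borane reduction of the free acid beside the lactone as in step 11, in the mirror-image series.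

Step 17
Reactants: 27 (3aR,6S,7S,7aR)-3a-hydroxy-7-(hydroxymethyl)-6-(propan-2-yl)hexahydro-2-benzofuran-1(3H)-one; 16 tert-butyl 3-[(tert-butyldimethylsilyl)oxy]-2-(diethoxyphosphoryl)propanoate
Product: 29 tert-butyl (2E)-2-{[(tert-butyldimethylsilyl)oxy]methyl}-3-[(3aR,6S,7R,7aR)-3a-hydroxy-1-oxo-6-(propan-2-yl)octahydro-2-benzofuran-7-yl]prop-2-enoate, via aldehyde 28 (not isolated)
Conditions: Dess–Martin periodinane, CH2Cl2, 0 → 23 °C, filtered; then 16 (1.5 equiv), NaH (1.4 equiv), THF, 0 → 23 °C
Reagents that add atoms: none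
Why: Oxidation and Horner–Wadsworth–Emmons olefination as in step 12; the acrylate is built while the ring is still saturated, so no β,γ-unsaturated aldehyde is ever handled.

Step 18
Reactants: 29 tert-butyl (2E)-2-{[(tert-butyldimethylsilyl)oxy]methyl}-3-[(3aR,6S,7R,7aR)-3a-hydroxy-1-oxo-6-(propan-2-yl)octahydro-2-benzofuran-7-yl]prop-2-enoate
Product: 32 (1R,2R,5S,6R)-6-[(1E)-3-tert-butoxy-2-{[(tert-butyldimethylsilyl)oxy]methyl}-3-oxoprop-1-en-1-yl]-2-{[(tert-butyldiphenylsilyl)oxy]methyl}-2-hydroxy-5-(propan-2-yl)cyclohexane-1-carboxylic acid, via lithium carboxylate 30 (not isolated), via bis-silylated ester 31 (not isolated)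
Conditions: LiOH·H2O (2 equiv), THF/H2O, 0 °C; evaporate, toluene azeotrope; TBDPSCl (2.5 equiv), imidazole (5 equiv), DMF, 23 °C; K2CO3 (cat.), MeOH/H2O, 0 °C; pH 5 buffer
Reagents that add atoms: lithium hydroxide, [Li+].[OH-]; tert-butyl(chloro)diphenylsilane, CC(C)(C)[Si](Cl)(c1ccccc1)c1ccccc1
Why: Lactone saponification and capping of O14′ as in step 13; this exposes the β-hydroxy acid (C2′ carboxyl on C1′, hydroxyl on C10′) needed for the next step.

Step 19
Reactants: 32 (1R,2R,5S,6R)-6-[(1E)-3-tert-butoxy-2-{[(tert-butyldimethylsilyl)oxy]methyl}-3-oxoprop-1-en-1-yl]-2-{[(tert-butyldiphenylsilyl)oxy]methyl}-2-hydroxy-5-(propan-2-yl)cyclohexane-1-carboxylic acid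
Product: 33 tert-butyl (2E)-2-{[(tert-butyldimethylsilyl)oxy]methyl}-3-[(1S,6S)-3-{[(tert-butyldiphenylsilyl)oxy]methyl}-6-(propan-2-yl)cyclohex-2-en-1-yl]prop-2-enoate
Conditions: N,N-dimethylformamide dineopentyl acetal (4 equiv), toluene, 4 Å MS, 90 °C
Reagents that add atoms: none
Why: Decarboxylative dehydration of a β-hydroxy acid with a formamide acetal; the tertiary C10′–OH is activated as an alkoxyformamidinium ion and leaves with loss of CO2 from C1′, which fixes the alkene at C1′=C10′; the tertiary centre allows E1 character although carboxyl and hydroxyl are trans-diequatorial, the neopentyl acetal cannot esterify the acid, and C6′ and C7′ are untouched.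

Step 20
Reactants: 33 tert-butyl (2E)-2-{[(tert-butyldimethylsilyl)oxy]methyl}-3-[(1S,6S)-3-{[(tert-butyldiphenylsilyl)oxy]methyl}-6-(propan-2-yl)cyclohex-2-en-1-yl]prop-2-enoate
Product: 35 (2E)-2-{[(tert-butyldimethylsilyl)oxy]methyl}-3-[(1S,6S)-3-{[(tert-butyldiphenylsilyl)oxy]methyl}-6-(propan-2-yl)cyclohex-2-en-1-yl]prop-2-enoic acid, via trimethylsilyl ester 34 (not isolated)
Conditions: TMSOTf (3 equiv), 2,6-lutidine (5 equiv), CH2Cl2, 0 → 23 °C; pH 5 buffer/THF
Reagents that add atoms: none
Why: Silyl-triflate-mediated cleavage of a tert-butyl ester (O-silylation, loss of isobutene) under non-acidic conditions leaves both silyl ethers and the skipped diene intact; the trimethylsilyl ester is hydrolysed on work-up.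

Step 21
Reactants: 25 tert-butyl (5aS,6R,9S,9aS)-9-{[(tert-butyldiphenylsilyl)oxy]methyl}-9-hydroxy-1-oxo-6-(propan-2-yl)-1,3,5a,6,7,8,9,9a-octahydro-2-benzoxepine-4-carboxylate
Product: 36 tert-butyl (5aS,6R,9S,9aS)-9-hydroxy-9-(hydroxymethyl)-1-oxo-6-(propan-2-yl)-1,3,5a,6,7,8,9,9a-octahydro-2-benzoxepine-4-carboxylate
Conditions: HF·pyridine, pyridine, THF, 0 → 23 °C; used at once
Reagents that add atoms: none
Why: Fluoride desilylation under mildly acidic, non-basic conditions frees the primary C14–OH; the product is carried on immediately because O14 could attack C2 and contract the ε-lactone to the γ-lactone.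

Step 22
Reactants: 36 tert-butyl (5aS,6R,9S,9aS)-9-hydroxy-9-(hydroxymethyl)-1-oxo-6-(propan-2-yl)-1,3,5a,6,7,8,9,9a-octahydro-2-benzoxepine-4-carboxylate; 35 (2E)-2-{[(tert-butyldimethylsilyl)oxy]methyl}-3-[(1S,6S)-3-{[(tert-butyldiphenylsilyl)oxy]methyl}-6-(propan-2-yl)cyclohex-2-en-1-yl]prop-2-enoic acid
Product: 37 tert-butyl (5aS,6R,9S,9aS)-9-({[(2E)-2-{[(tert-butyldimethylsilyl)oxy]methyl}-3-[(1S,6S)-3-{[(tert-butyldiphenylsilyl)oxy]methyl}-6-(propan-2-yl)cyclohex-2-en-1-yl]prop-2-enoyl]oxy}methyl)-9-hydroxy-1-oxo-6-(propan-2-yl)-1,3,5a,6,7,8,9,9a-octahydro-2-benzoxepine-4-carboxylate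
Conditions: MNBA (1.2 equiv), Et3N (3 equiv), DMAP (0.2 equiv), CH2Cl2, 0 → 23 °C
Reagents that add atoms: none
Why: Shiina esterification; the primary C14–OH is acylated in preference to the tertiary C10–OH, and catalytic DMAP with a mild amine should keep both the γ-proton (C6′–H) of the activated acid and the hydroxy ε-lactone from isomerising.

Step 23
Reactants: 37 tert-butyl (5aS,6R,9S,9aS)-9-({[(2E)-2-{[(tert-butyldimethylsilyl)oxy]methyl}-3-[(1S,6S)-3-{[(tert-butyldiphenylsilyl)oxy]methyl}-6-(propan-2-yl)cyclohex-2-en-1-yl]prop-2-enoyl]oxy}methyl)-9-hydroxy-1-oxo-6-(propan-2-yl)-1,3,5a,6,7,8,9,9a-octahydro-2-benzoxepine-4-carboxylate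
Product: 39 (5aS,6R,9S,9aS)-9-hydroxy-9-({[(2E)-2-(hydroxymethyl)-3-[(1S,6S)-3-(hydroxymethyl)-6-(propan-2-yl)cyclohex-2-en-1-yl]prop-2-enoyl]oxy}methyl)-1-oxo-6-(propan-2-yl)-1,3,5a,6,7,8,9,9a-octahydro-2-benzoxepine-4-carboxylic acid, via bis(trimethylsilyl) intermediate 38 (not isolated)
Conditions: TMSOTf (4 equiv), 2,6-lutidine (6 equiv), CH2Cl2, 0 °C; MeOH quench, concentrate; HF·pyridine, THF, 0 → 23 °C
Reagents that add atoms: none
Why: The tert-butyl ester is cleaved as in step 20 (the tertiary hydroxyl is silylated in passing) and HF·pyridine then removes every silyl group; neither operation is basic, so the ε-lactone, the ester link and the doubly allylic C6′–H are not endangered.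

## Compound list

1 | methyl 5-bromofuran-2-carboxylate | COC(=O)c1ccc(Br)o1 | starting material
2 | isopropylzinc bromide | CC(C)[Zn]Br | starting material
3 | methyl 5-(propan-2-yl)furan-2-carboxylate | COC(=O)c1ccc(C(C)C)o1 | intermediate
4 | [5-(propan-2-yl)furan-2-yl]methanol | CC(C)c1ccc(CO)o1 | intermediate
5 | maleic anhydride | O=C1OC(=O)C=C1 | starting material
6 | 5-isopropylfurfuryl hydrogen maleate, (2Z)-4-oxo-4-{[5-(propan-2-yl)furan-2-yl]methoxy}but-2-enoic acid | CC(C)c1ccc(COC(=O)/C=C\C(=O)O)o1 | intermediate (not isolated)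
7 | rac-exo-4-oxo-7-(propan-2-yl)-3,10-dioxatricyclo[5.2.1.0^1,5]dec-8-ene-6-carboxylic acid (racemate, one enantiomer drawn) | CC(C)[C@@]12C=C[C@]3(COC(=O)[C@@H]3[C@@H]1C(=O)O)O2 | intermediate
8 | rac-(3aS,7S,7aR)-3a-hydroxy-1-oxo-6-(propan-2-yl)-1,3,3a,4,7,7a-hexahydro-2-benzofuran-7-carboxylic acid (racemate, one enantiomer drawn) | CC(C)C1=CC[C@@]2(O)COC(=O)[C@@H]2[C@@H]1C(=O)O | intermediate
9 | rac-(3aS,6R,7R,7aR)-3a-hydroxy-1-oxo-6-(propan-2-yl)octahydro-2-benzofuran-7-carboxylic acid (racemate, one enantiomer drawn) | CC(C)[C@H]1CC[C@@]2(O)COC(=O)[C@@H]2[C@@H]1C(=O)O | intermediate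
10 | rac-(3aS,6R,7R,7aS)-3a-hydroxy-1-oxo-6-(propan-2-yl)octahydro-2-benzofuran-7-carboxylic acid (racemate, one enantiomer drawn) | CC(C)[C@H]1CC[C@@]2(O)COC(=O)[C@H]2[C@@H]1C(=O)O | intermediate
11 | 1-phenylethylammonium (3aS,6R,7R,7aS)-3a-hydroxy-1-oxo-6-(propan-2-yl)octahydro-2-benzofuran-7-carboxylate (one amine enantiomer; the SMILES here, for 12 and in steps 7 and 8 omit the configuration of the amine) | CC(C)[C@H]1CC[C@@]2(O)COC(=O)[C@H]2[C@@H]1C(=O)[O-].CC([NH3+])c1ccccc1 | intermediate
12 | 1-phenylethylammonium (3aR,6S,7S,7aR)-3a-hydroxy-1-oxo-6-(propan-2-yl)octahydro-2-benzofuran-7-carboxylate | CC(C)[C@@H]1CC[C@]2(O)COC(=O)[C@@H]2[C@H]1C(=O)[O-].CC([NH3+])c1ccccc1 | intermediate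
13 | diethyl (2-hydroxyethyl)phosphonate | CCOP(=O)(CCO)OCC | starting material
14 | diethyl {2-[(tert-butyldimethylsilyl)oxy]ethyl}phosphonate | CCOP(=O)(CCO[Si](C)(C)C(C)(C)C)OCC | intermediate
15 | di-tert-butyl dicarbonate | CC(C)(C)OC(=O)OC(=O)OC(C)(C)C | starting material
16 | tert-butyl 3-[(tert-butyldimethylsilyl)oxy]-2-(diethoxyphosphoryl)propanoate (racemic; its stereocenter is lost in the olefination) | CCOP(=O)(OCC)C(CO[Si](C)(C)C(C)(C)C)C(=O)OC(C)(C)C | intermediate
17 | (3aS,6R,7R,7aS)-3a-hydroxy-1-oxo-6-(propan-2-yl)octahydro-2-benzofuran-7-carboxylic acid | CC(C)[C@H]1CC[C@@]2(O)COC(=O)[C@H]2[C@@H]1C(=O)O | intermediate (not isolated)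
18 | (3aS,6R,7R,7aS)-3a-hydroxy-7-(hydroxymethyl)-6-(propan-2-yl)hexahydro-2-benzofuran-1(3H)-one | CC(C)[C@H]1CC[C@@]2(O)COC(=O)[C@H]2[C@@H]1CO | intermediate
19 | (3aS,6R,7R,7aS)-3a-hydroxy-1-oxo-6-(propan-2-yl)octahydro-2-benzofuran-7-carbaldehyde | CC(C)[C@H]1CC[C@@]2(O)COC(=O)[C@H]2[C@@H]1C=O | intermediate (not isolated)
20 | tert-butyl (2E)-2-{[(tert-butyldimethylsilyl)oxy]methyl}-3-[(3aS,6R,7S,7aS)-3a-hydroxy-1-oxo-6-(propan-2-yl)octahydro-2-benzofuran-7-yl]prop-2-enoate | CC(C)[C@H]1CC[C@@]2(O)COC(=O)[C@H]2[C@@H]1/C=C(\CO[Si](C)(C)C(C)(C)C)C(=O)OC(C)(C)C | intermediate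
21 | lithium (1S,2S,5R,6S)-6-[(1E)-3-tert-butoxy-2-{[(tert-butyldimethylsilyl)oxy]methyl}-3-oxoprop-1-en-1-yl]-2-hydroxy-2-(hydroxymethyl)-5-(propan-2-yl)cyclohexane-1-carboxylate | CC(C)[C@H]1CC[C@@](O)(CO)[C@@H](C(=O)[O-])[C@@H]1/C=C(\CO[Si](C)(C)C(C)(C)C)C(=O)OC(C)(C)C.[Li+] | intermediate (not isolated)
22 | tert-butyldiphenylsilyl (1S,2S,5R,6S)-6-[(1E)-3-tert-butoxy-2-{[(tert-butyldimethylsilyl)oxy]methyl}-3-oxoprop-1-en-1-yl]-2-{[(tert-butyldiphenylsilyl)oxy]methyl}-2-hydroxy-5-(propan-2-yl)cyclohexane-1-carboxylate | CC(C)[C@H]1CC[C@@](O)(CO[Si](c2ccccc2)(c2ccccc2)C(C)(C)C)[C@@H](C(=O)O[Si](c2ccccc2)(c2ccccc2)C(C)(C)C)[C@@H]1/C=C(\CO[Si](C)(C)C(C)(C)C)C(=O)OC(C)(C)C | intermediate (not isolated)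
23 | (1S,2S,5R,6S)-6-[(1E)-3-tert-butoxy-2-{[(tert-butyldimethylsilyl)oxy]methyl}-3-oxoprop-1-en-1-yl]-2-{[(tert-butyldiphenylsilyl)oxy]methyl}-2-hydroxy-5-(propan-2-yl)cyclohexane-1-carboxylic acid | CC(C)[C@H]1CC[C@@](O)(CO[Si](c2ccccc2)(c2ccccc2)C(C)(C)C)[C@@H](C(=O)O)[C@@H]1/C=C(\CO[Si](C)(C)C(C)(C)C)C(=O)OC(C)(C)C | intermediate
24 | (1S,2S,5R,6S)-6-[(1E)-3-tert-butoxy-2-(hydroxymethyl)-3-oxoprop-1-en-1-yl]-2-{[(tert-butyldiphenylsilyl)oxy]methyl}-2-hydroxy-5-(propan-2-yl)cyclohexane-1-carboxylic acid | CC(C)[C@H]1CC[C@@](O)(CO[Si](c2ccccc2)(c2ccccc2)C(C)(C)C)[C@@H](C(=O)O)[C@@H]1/C=C(\CO)C(=O)OC(C)(C)C | intermediate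
25 | tert-butyl (5aS,6R,9S,9aS)-9-{[(tert-butyldiphenylsilyl)oxy]methyl}-9-hydroxy-1-oxo-6-(propan-2-yl)-1,3,5a,6,7,8,9,9a-octahydro-2-benzoxepine-4-carboxylate | CC(C)[C@H]1CC[C@@](O)(CO[Si](c3ccccc3)(c3ccccc3)C(C)(C)C)[C@H]2C(=O)OCC(C(=O)OC(C)(C)C)=C[C@H]12 | intermediate
26 | (3aR,6S,7S,7aR)-3a-hydroxy-1-oxo-6-(propan-2-yl)octahydro-2-benzofuran-7-carboxylic acid | CC(C)[C@@H]1CC[C@]2(O)COC(=O)[C@@H]2[C@H]1C(=O)O | intermediate (not isolated)
27 | (3aR,6S,7S,7aR)-3a-hydroxy-7-(hydroxymethyl)-6-(propan-2-yl)hexahydro-2-benzofuran-1(3H)-one | CC(C)[C@@H]1CC[C@]2(O)COC(=O)[C@@H]2[C@H]1CO | intermediate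
28 | (3aR,6S,7S,7aR)-3a-hydroxy-1-oxo-6-(propan-2-yl)octahydro-2-benzofuran-7-carbaldehyde | CC(C)[C@@H]1CC[C@]2(O)COC(=O)[C@@H]2[C@H]1C=O | intermediate (not isolated)
29 | tert-butyl (2E)-2-{[(tert-butyldimethylsilyl)oxy]methyl}-3-[(3aR,6S,7R,7aR)-3a-hydroxy-1-oxo-6-(propan-2-yl)octahydro-2-benzofuran-7-yl]prop-2-enoate | CC(C)[C@@H]1CC[C@]2(O)COC(=O)[C@@H]2[C@H]1/C=C(\CO[Si](C)(C)C(C)(C)C)C(=O)OC(C)(C)C | intermediate
30 | lithium (1R,2R,5S,6R)-6-[(1E)-3-tert-butoxy-2-{[(tert-butyldimethylsilyl)oxy]methyl}-3-oxoprop-1-en-1-yl]-2-hydroxy-2-(hydroxymethyl)-5-(propan-2-yl)cyclohexane-1-carboxylate | CC(C)[C@@H]1CC[C@](O)(CO)[C@H](C(=O)[O-])[C@H]1/C=C(\CO[Si](C)(C)C(C)(C)C)C(=O)OC(C)(C)C.[Li+] | intermediate (not isolated)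
31 | tert-butyldiphenylsilyl (1R,2R,5S,6R)-6-[(1E)-3-tert-butoxy-2-{[(tert-butyldimethylsilyl)oxy]methyl}-3-oxoprop-1-en-1-yl]-2-{[(tert-butyldiphenylsilyl)oxy]methyl}-2-hydroxy-5-(propan-2-yl)cyclohexane-1-carboxylate | CC(C)[C@@H]1CC[C@](O)(CO[Si](c2ccccc2)(c2ccccc2)C(C)(C)C)[C@H](C(=O)O[Si](c2ccccc2)(c2ccccc2)C(C)(C)C)[C@H]1/C=C(\CO[Si](C)(C)C(C)(C)C)C(=O)OC(C)(C)C | intermediate (not isolated)
32 | (1R,2R,5S,6R)-6-[(1E)-3-tert-butoxy-2-{[(tert-butyldimethylsilyl)oxy]methyl}-3-oxoprop-1-en-1-yl]-2-{[(tert-butyldiphenylsilyl)oxy]methyl}-2-hydroxy-5-(propan-2-yl)cyclohexane-1-carboxylic acid | CC(C)[C@@H]1CC[C@](O)(CO[Si](c2ccccc2)(c2ccccc2)C(C)(C)C)[C@H](C(=O)O)[C@H]1/C=C(\CO[Si](C)(C)C(C)(C)C)C(=O)OC(C)(C)C | intermediate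
33 | tert-butyl (2E)-2-{[(tert-butyldimethylsilyl)oxy]methyl}-3-[(1S,6S)-3-{[(tert-butyldiphenylsilyl)oxy]methyl}-6-(propan-2-yl)cyclohex-2-en-1-yl]prop-2-enoate | CC(C)[C@@H]1CCC(CO[Si](c2ccccc2)(c2ccccc2)C(C)(C)C)=C[C@H]1/C=C(\CO[Si](C)(C)C(C)(C)C)C(=O)OC(C)(C)C | intermediate
34 | trimethylsilyl (2E)-2-{[(tert-butyldimethylsilyl)oxy]methyl}-3-[(1S,6S)-3-{[(tert-butyldiphenylsilyl)oxy]methyl}-6-(propan-2-yl)cyclohex-2-en-1-yl]prop-2-enoate | CC(C)[C@@H]1CCC(CO[Si](c2ccccc2)(c2ccccc2)C(C)(C)C)=C[C@H]1/C=C(\CO[Si](C)(C)C(C)(C)C)C(=O)O[Si](C)(C)C | intermediate (not isolated)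
35 | (2E)-2-{[(tert-butyldimethylsilyl)oxy]methyl}-3-[(1S,6S)-3-{[(tert-butyldiphenylsilyl)oxy]methyl}-6-(propan-2-yl)cyclohex-2-en-1-yl]prop-2-enoic acid | CC(C)[C@@H]1CCC(CO[Si](c2ccccc2)(c2ccccc2)C(C)(C)C)=C[C@H]1/C=C(\CO[Si](C)(C)C(C)(C)C)C(=O)O | intermediate
36 | tert-butyl (5aS,6R,9S,9aS)-9-hydroxy-9-(hydroxymethyl)-1-oxo-6-(propan-2-yl)-1,3,5a,6,7,8,9,9a-octahydro-2-benzoxepine-4-carboxylate | CC(C)[C@H]1CC[C@@](O)(CO)[C@H]2C(=O)OCC(C(=O)OC(C)(C)C)=C[C@H]12 | intermediate
37 | tert-butyl (5aS,6R,9S,9aS)-9-({[(2E)-2-{[(tert-butyldimethylsilyl)oxy]methyl}-3-[(1S,6S)-3-{[(tert-butyldiphenylsilyl)oxy]methyl}-6-(propan-2-yl)cyclohex-2-en-1-yl]prop-2-enoyl]oxy}methyl)-9-hydroxy-1-oxo-6-(propan-2-yl)-1,3,5a,6,7,8,9,9a-octahydro-2-benzoxepine-4-carboxylate | CC(C)[C@H]1CC[C@@](O)(COC(=O)/C(=C/[C@@H]2C=C(CO[Si](c3ccccc3)(c3ccccc3)C(C)(C)C)CC[C@H]2C(C)C)CO[Si](C)(C)C(C)(C)C)[C@H]2C(=O)OCC(C(=O)OC(C)(C)C)=C[C@H]12 | intermediate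
38 | trimethylsilyl ester and C10 trimethylsilyl ether of the acid derived from 37 (C15′–OTBS and C14′–OTBDPS still in place) | CC(C)[C@H]1CC[C@@](O[Si](C)(C)C)(COC(=O)/C(=C/[C@@H]2C=C(CO[Si](c3ccccc3)(c3ccccc3)C(C)(C)C)CC[C@H]2C(C)C)CO[Si](C)(C)C(C)(C)C)[C@H]2C(=O)OCC(C(=O)O[Si](C)(C)C)=C[C@H]12 | intermediate (not isolated)
39 | (5aS,6R,9S,9aS)-9-hydroxy-9-({[(2E)-2-(hydroxymethyl)-3-[(1S,6S)-3-(hydroxymethyl)-6-(propan-2-yl)cyclohex-2-en-1-yl]prop-2-enoyl]oxy}methyl)-1-oxo-6-(propan-2-yl)-1,3,5a,6,7,8,9,9a-octahydro-2-benzoxepine-4-carboxylic acid (CNP0361406.8) | CC(C)[C@H]1CC[C@@](O)(COC(=O)/C(=C/[C@@H]2C=C(CO)CC[C@H]2C(C)C)CO)[C@H]2C(=O)OCC(C(=O)O)=C[C@H]12 | target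

## Step count and least certain steps

Total step count: 23. Longest linear sequence: 15 steps (steps 1–7, 11–15, 21–23).

**Step 4 (proposed new method).**
- What may go wrong: the allyl cation may lose a proton, after which dehydration and aromatisation to a phthalide follow. Alternatively hydride may be captured at the tertiary terminus C7, which would move the alkene to C8=C9 and leave C7 without control.
- Hydroalumination with Ni(cod)2 and iBu2AlH is not a remedy: aluminium would add next to the less hindered C10 bridgehead and cleave the wrong C–O bond, and the hydride would reduce the lactone.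
- Fallback with known chemistry, setting out from 7: hydrogenation over Pd/C (H2, EtOAc) gives rac-exo-4-oxo-7-(propan-2-yl)-3,10-dioxatricyclo[5.2.1.0^1,5]decane-6-carboxylic acid F1. Its ether bridge is then opened with BF3·OEt2 in CH2Cl2 by the E1 path known for 1,4-cineole. Ionisation at the isopropyl bridgehead and loss of a proton should give 8 together with its exocyclic isomer rac-(3aS,7S,7aR)-3a-hydroxy-1-oxo-6-(propan-2-ylidene)octahydro-2-benzofuran-7-carboxylic acid F2. Both are reduced under the conditions of step 5, and the fallback rejoins the route at 9.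

**Step 3 (key step).**
- What may go wrong: the cycloaddition equilibrium may stop short of completion because a quaternary isopropyl bridgehead is formed, and the acidic half-ester may lose its electron-rich furfuryl group by solvolysis before it cyclises.
- Fallback, setting out from 4: silylation (TBSCl, imidazole) gives tert-butyldimethyl{[5-(propan-2-yl)furan-2-yl]methoxy}silane F3. An untethered Diels–Alder reaction with 5 (Et2O, 23 °C, or high pressure) gives under thermodynamic control rac-exo-1-{[(tert-butyldimethylsilyl)oxy]methyl}-4-(propan-2-yl)-7-oxabicyclo[2.2.1]hept-5-ene-2,3-dicarboxylic anhydride F4. HF·pyridine then removes the silyl group, and the bridgehead CH2OH opens the anhydride at the nearer carbonyl, which returns the route at 7.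

**Step 6.**
- What may go wrong: enolisation at C1 may be slow because the substrate is a carboxylate under the basic conditions, and forcing it invites β-elimination of the tertiary hydroxyl to a butenolide.
- Fallback, setting out from 9: benzylation (BnBr, K2CO3, DMF) gives benzyl rac-(3aS,6R,7R,7aR)-3a-hydroxy-1-oxo-6-(propan-2-yl)octahydro-2-benzofuran-7-carboxylate F5. DBU in toluene epimerises this neutral ester to benzyl rac-(3aS,6R,7R,7aS)-3a-hydroxy-1-oxo-6-(propan-2-yl)octahydro-2-benzofuran-7-carboxylate F6, and hydrogenolysis (H2, Pd/C) returns 10.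

**Step 19.**
- What may go wrong: fragmentation may be sluggish, because the carboxyl and the activated hydroxyl cannot become antiperiplanar without a ring flip that places the isopropyl group axial; elimination toward C9′ or C14′ may then compete.
- Fallback, setting out from 32: the acid is converted (2-mercaptopyridine N-oxide, carbodiimide) into the 2-thioxopyridin-1(2H)-yl ester of 32 F7. Photolysis with diphenyl diselenide (Barton decarboxylative selenation) gives tert-butyl (2E)-2-{[(tert-butyldimethylsilyl)oxy]methyl}-3-[(1R,3S,6S)-3-{[(tert-butyldiphenylsilyl)oxy]methyl}-3-hydroxy-2-(phenylselanyl)-6-(propan-2-yl)cyclohexyl]prop-2-enoate F8 as a mixture of C1′ epimers. SOCl2/Et3N then effects the regiospecific elimination of the β-hydroxy selenide and returns 33.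

**Step 21 (with step 22).**
- What may go wrong: acyl transfer of C2 from O15 to the freed O14, that is, ring contraction to the cis-fused γ-lactone, during desilylation or during the DMAP-mediated coupling.
- Fallback, setting out from 20 and keeping C2 away from the ester level while O14 is acylated:
  - MeNH(OMe)·HCl/AlMe3 opens the lactone to the hydroxy Weinreb amide of 20, N-methoxy-N-methyl amide with free C14–OH F9.
  - MNBA coupling with 35 gives the C14 ester of F9 with acid 35 F10.
  - Cp2Zr(H)Cl reduces the amide to the C2 aldehyde F11, and NaClO2 (NaH2PO4, 2-methylbut-2-ene) oxidises it to the C2 carboxylic acid F12.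
  - HF·pyridine removes the three silyl groups to give the seco acid with free C15–OH, C15′–OH and C14′–OH F13.
  - MNBA lactonisation, in which the seven-membered ring is by far the nearest closure, gives the tert-butyl ester of the target F14.
  - TMSOTf/2,6-lutidine followed by mild aqueous acid returns the route at 39.

## Further compounds

F1 | step 4 | rac-exo-4-oxo-7-(propan-2-yl)-3,10-dioxatricyclo[5.2.1.0^1,5]decane-6-carboxylic acid | CC(C)[C@@]12CC[C@]3(COC(=O)[C@@H]3[C@@H]1C(=O)O)O2
F2 | step 4 | rac-(3aS,7S,7aR)-3a-hydroxy-1-oxo-6-(propan-2-ylidene)octahydro-2-benzofuran-7-carboxylic acid | CC(C)=C1CC[C@@]2(O)COC(=O)[C@@H]2[C@@H]1C(=O)O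
F3 | step 3 | tert-butyldimethyl{[5-(propan-2-yl)furan-2-yl]methoxy}silane | CC(C)c1ccc(CO[Si](C)(C)C(C)(C)C)o1
F4 | step 3 | rac-exo-1-{[(tert-butyldimethylsilyl)oxy]methyl}-4-(propan-2-yl)-7-oxabicyclo[2.2.1]hept-5-ene-2,3-dicarboxylic anhydride | CC(C)[C@]12C=C[C@](CO[Si](C)(C)C(C)(C)C)(O1)[C@@H]1C(=O)OC(=O)[C@H]21
F5 | step 6 | benzyl rac-(3aS,6R,7R,7aR)-3a-hydroxy-1-oxo-6-(propan-2-yl)octahydro-2-benzofuran-7-carboxylate | CC(C)[C@H]1CC[C@@]2(O)COC(=O)[C@@H]2[C@@H]1C(=O)OCc1ccccc1
F6 | step 6 | benzyl rac-(3aS,6R,7R,7aS)-3a-hydroxy-1-oxo-6-(propan-2-yl)octahydro-2-benzofuran-7-carboxylate | CC(C)[C@H]1CC[C@@]2(O)COC(=O)[C@H]2[C@@H]1C(=O)OCc1ccccc1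
F7 | step 19 | 2-thioxopyridin-1(2H)-yl ester of 32 | CC(C)[C@@H]1CC[C@](O)(CO[Si](c2ccccc2)(c2ccccc2)C(C)(C)C)[C@H](C(=O)On2ccccc2=S)[C@H]1/C=C(\CO[Si](C)(C)C(C)(C)C)C(=O)OC(C)(C)C
F8 | step 19 | tert-butyl (2E)-2-{[(tert-butyldimethylsilyl)oxy]methyl}-3-[(1R,3S,6S)-3-{[(tert-butyldiphenylsilyl)oxy]methyl}-3-hydroxy-2-(phenylselanyl)-6-(propan-2-yl)cyclohexyl]prop-2-enoate (mixture of C1′ epimers) | CC(C)[C@@H]1CC[C@](O)(CO[Si](c2ccccc2)(c2ccccc2)C(C)(C)C)C([Se]c2ccccc2)[C@H]1/C=C(\CO[Si](C)(C)C(C)(C)C)C(=O)OC(C)(C)C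
F9 | step 21 | hydroxy Weinreb amide of 20, N-methoxy-N-methyl amide with free C14–OH | CC(C)[C@H]1CC[C@@](O)(CO)[C@@H](C(=O)N(C)OC)[C@@H]1/C=C(\CO[Si](C)(C)C(C)(C)C)C(=O)OC(C)(C)C
F10 | step 21 | C14 ester of F9 with acid 35 | CC(C)[C@H]1CC[C@@](O)(COC(=O)/C(=C/[C@@H]2C=C(CO[Si](c3ccccc3)(c3ccccc3)C(C)(C)C)CC[C@H]2C(C)C)CO[Si](C)(C)C(C)(C)C)[C@@H](C(=O)N(C)OC)[C@@H]1/C=C(\CO[Si](C)(C)C(C)(C)C)C(=O)OC(C)(C)C
F11 | step 21 | C2 aldehyde | CC(C)[C@H]1CC[C@@](O)(COC(=O)/C(=C/[C@@H]2C=C(CO[Si](c3ccccc3)(c3ccccc3)C(C)(C)C)CC[C@H]2C(C)C)CO[Si](C)(C)C(C)(C)C)[C@@H](C=O)[C@@H]1/C=C(\CO[Si](C)(C)C(C)(C)C)C(=O)OC(C)(C)C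
F12 | step 21 | C2 carboxylic acid | CC(C)[C@H]1CC[C@@](O)(COC(=O)/C(=C/[C@@H]2C=C(CO[Si](c3ccccc3)(c3ccccc3)C(C)(C)C)CC[C@H]2C(C)C)CO[Si](C)(C)C(C)(C)C)[C@@H](C(=O)O)[C@@H]1/C=C(\CO[Si](C)(C)C(C)(C)C)C(=O)OC(C)(C)C
F13 | step 21 | seco acid with free C15–OH, C15′–OH and C14′–OH | CC(C)[C@H]1CC[C@@](O)(COC(=O)/C(=C/[C@@H]2C=C(CO)CC[C@H]2C(C)C)CO)[C@@H](C(=O)O)[C@@H]1/C=C(\CO)C(=O)OC(C)(C)C
F14 | step 21 | tert-butyl ester of the target | CC(C)[C@H]1CC[C@@](O)(COC(=O)/C(=C/[C@@H]2C=C(CO)CC[C@H]2C(C)C)CO)[C@H]2C(=O)OCC(C(=O)OC(C)(C)C)=C[C@H]12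
A1 | alternative 1 | 3-[(4-methoxybenzyl)oxy]propanal | COc1ccc(COCCC=O)cc1
A2 | alternative 1 | (E)-3-methyl-1-nitrobut-1-ene | CC(C)/C=C/[N+](=O)[O-]
A3 | alternative 1 | ethyl 2-(diethoxyphosphoryl)acrylate | C=C(C(=O)OCC)P(=O)(OCC)OCC
A4 | alternative 1 | ethyl 3-{[(4-methoxybenzyl)oxy]methyl}-5-nitro-4-(propan-2-yl)cyclohex-1-ene-1-carboxylate | CCOC(=O)C1=C[C@@H](COCc2ccc(OC)cc2)[C@H](C(C)C)[C@@H]([N+](=O)[O-])C1
A5 | alternative 2 | trans-fused β,γ-unsaturated decalone, 2-(trimethylsilyl)ethyl ester, C14 TBS ether | CC(C)[C@H]1CC[C@@](O)(CO[Si](C)(C)C(C)(C)C)[C@H]2C(=O)CC(C(=O)OCC[Si](C)(C)C)=C[C@H]12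
A6 | alternative 2 | protected bicyclic ε-lactone half | CC(C)[C@H]1CC[C@@](O)(CO[Si](C)(C)C(C)(C)C)[C@H]2C(=O)OCC(C(=O)OCC[Si](C)(C)C)=C[C@H]12
A7 | alternative 3 | cyclopropane-fused keto aldehyde with a cis 1-(alkoxycarbonyl)vinyl group | CC(C)[C@H]1CCC(=O)[C@]2(C=O)[C@@H](C(=C)C(=O)OCC[Si](C)(C)C)[C@H]12
A8 | alternative 3 | fused 2,5-dihydrooxepine (vinylogous ester) | CC(C)[C@H]1CCC(=O)C2=COCC(C(=O)OCC[Si](C)(C)C)=C[C@H]12
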